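Broussonol A is cut at C2–C1′ (Negishi union of a C2-zincated 3-(MOM-oxy)chromone with a bromochromene) and, decisively, within ring A. There the C8a oxygen (O1) and the 1,1-dimethylallyl group on C8 sit on adjacent carbons, with the C7 oxygen on the other flank of C8, so both can be placed across the two carbons of one aryne. In a single operation prenyl oxide adds to 3,5-bis(MOM-oxy)benzyne and the ortho carbanion captures the allyl unit with inversion, giving the C–O and C–C bonds and a lone free phenol, the future O1. The precursor is a phloroglucinol-derived 2-(trimethylsilyl)aryl triflate bearing two MOM ethers, paired with potassium prenyl oxide.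

Key step: step 6

Remark on the chemistry: the methyl ether of the bromophenol starting material has no counterpart in the target, whose C3′ oxygen is a free hydroxyl. It is therefore exchanged for a MOM ether at the chromene stage (steps 13 and 14), so that one mild acidic step releases all four hydroxyls.

Step 1
Reactants: 1 phloroglucinol (benzene-1,3,5-triol)
Product: 2 3,5-bis(methoxymethoxy)phenol
Conditions: MOMCl (2.0 equiv), i-Pr2NEt, DMF/CH2Cl2, 0 °C to rt; chromatographic separation from mono- and tris-ether
Reagents that add atoms: chloromethyl methyl ether, COCCl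
Why: O-alkylation (MOM protection) of the symmetrical triol is statistical, and the bis-ether should be separable by polarity from the mono-ether (which can be resubjected) and the tris-ether.

Step 2
Reactants: 2 3,5-bis(methoxymethoxy)phenol
Product: 3 3,5-bis(methoxymethoxy)phenyl N-(propan-2-yl)carbamate
Conditions: i-PrNCO, Et3N (cat.), CH2Cl2, rt
Reagents that add atoms: isopropyl isocyanate, CC(C)N=C=O
Why: Base-catalysed addition of a phenol to an isocyanate gives the aryl carbamate, a strong ortho-directing group that can later be removed under mild base.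

Step 3
Reactants: 3 3,5-bis(methoxymethoxy)phenyl N-(propan-2-yl)carbamate
Product: 7 3,5-bis(methoxymethoxy)-2-(trimethylsilyl)phenyl N-(propan-2-yl)carbamate, via N-silyl carbamate 4 (not isolated), via aryllithium 5 (not isolated), via bis-silyl carbamate 6 (not isolated)
Conditions: TMSOTf, TMEDA, Et2O, 0 °C to rt; n-BuLi, TMEDA, −78 °C; TMSCl, −78 °C to rt; aq NH4Cl
Reagents that add atoms: chlorotrimethylsilane, C[Si](C)(C)Cl
Why: Directed ortho-metalation: the N-silylated carbamate formed in the flask is the strongest director on the ring and cooperates with the neighbouring MOM-oxy group, so lithiation and C-silylation should occur between these two groups and not between the two MOM ethers, and the labile N–Si bond is hydrolysed on work-up.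

Step 4
Reactants: 7 3,5-bis(methoxymethoxy)-2-(trimethylsilyl)phenyl N-(propan-2-yl)carbamate
Product: 9 3,5-bis(methoxymethoxy)-2-(trimethylsilyl)phenyl trifluoromethanesulfonate, via silylphenol 8 (not isolated)
Conditions: DBU, Et2NH, MeCN, 40 °C; then PhNTf2, rt
Reagents that add atoms: N-phenylbis(trifluoromethanesulfonimide), O=S(=O)(N(c1ccccc1)S(=O)(=O)C(F)(F)F)C(F)(F)F
Why: E1cB cleavage of the N-monosubstituted carbamate (the isocyanate is trapped by diethylamine) releases the hindered phenoxide, which is triflated in the same flask under non-acidic conditions that spare the aryl–silicon bond and the MOM ethers.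

Step 5
Reactants: 10 3-methylbut-2-en-1-ol
Product: 11 potassium 3-methylbut-2-en-1-olate (THF solution, used directly)
Conditions: KH (oil-free, 1.05 equiv), THF, 0 °C to rt; cannula filtration from residual KH
Reagents that add atoms: potassium hydride, [KH]
Why: Irreversible deprotonation of the alcohol by potassium hydride gives an alkoxide solution that contains neither residual alcohol nor any other proton donor.

Step 6
Reactants: 9 3,5-bis(methoxymethoxy)-2-(trimethylsilyl)phenyl trifluoromethanesulfonate; 11 potassium 3-methylbut-2-en-1-olate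
Product: 14 3,5-bis(methoxymethoxy)-2-(2-methylbut-3-en-2-yl)phenol, via aryne 12 (not isolated), via aryl potassium 13 (not isolated)
Conditions: KF (spray-dried), 18-crown-6, THF, 0 °C to rt, 9 added slowly to 11 (2.5 equiv); then aq NH4Cl
Reagents that add atoms: none
Why: Proposed new method: fluoride removes the silyl group and triflate departs to give aryne 12, to which alkoxide 11 adds at the aryne carbon not flanked by a MOM-oxy group, so that the negative charge settles on the carbon ortho to that oxygen (aryl potassium 13). With no proton donor present, this sp2 carbanion attacks the dimethyl-bearing alkene terminus of its own prenyl ether through a six-membered transition state while the O–CH2 bond breaks, an anion-driven aromatic oxa-Claisen ([3,3]) shift with allyl inversion that expels a phenoxide. The closest known reaction types are the aza-Claisen rearrangement of the zwitterions formed from arynes and tertiary allylamines, the addition of alkoxides to arynes, and the thermal Claisen rearrangement of aryl prenyl ethers. No ring is closed and no stereocentre is created, since the new quaternary carbon carries two identical methyl groups. The step needs O-attack at the remote aryne carbon and C–C bond formation ahead of protonation: the inductive pull of the flanking MOM-oxy group directs the alkoxide, and the dry fluoride and crown-ether medium with fully deprotonated alcohol leaves the intramolecular shift, driven by the exchange of an aryl carbanion for a phenoxide, as the fastest outlet.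

Step 7
Reactants: 14 3,5-bis(methoxymethoxy)-2-(2-methylbut-3-en-2-yl)phenol
Product: 15 2-hydroxy-4,6-bis(methoxymethoxy)-3-(2-methylbut-3-en-2-yl)benzaldehyde
Conditions: MgCl2, Et3N, (CH2O)n, MeCN, reflux
Reagents that add atoms: paraformaldehyde (as formaldehyde), C=O
Why: Magnesium-mediated ortho-formylation (Casnati–Skattebøl) delivers formaldehyde within the magnesium phenoxide to the only free position ortho to the hydroxyl, as is known for 2-tert-alkylphenols, and the basic medium spares the MOM ethers.

Step 8
Reactants: 15 2-hydroxy-4,6-bis(methoxymethoxy)-3-(2-methylbut-3-en-2-yl)benzaldehyde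
Product: 16 2-[1-hydroxy-2-(methoxymethoxy)ethyl]-3,5-bis(methoxymethoxy)-6-(2-methylbut-3-en-2-yl)phenol (racemic)
Conditions: NaH, THF, 0 °C; then Bu3SnCH2OMOM/n-BuLi (premixed, THF, −78 °C), −78 to −40 °C; aq NH4Cl
Reagents that add atoms: tributyl[(methoxymethoxy)methyl]stannane, CCCC[Sn](CCCC)(CCCC)COCOC
Why: Tin–lithium exchange generates (methoxymethoxy)methyllithium, which adds 1,2 to the aldehyde of the preformed sodium phenoxide (α-alkoxy organolithium addition to a carbonyl); the new carbinol centre forms as a racemate and is erased in step 9.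

Step 9
Reactants: 16 2-[1-hydroxy-2-(methoxymethoxy)ethyl]-3,5-bis(methoxymethoxy)-6-(2-methylbut-3-en-2-yl)phenol
Product: 17 1-[2-hydroxy-4,6-bis(methoxymethoxy)-3-(2-methylbut-3-en-2-yl)phenyl]-2-(methoxymethoxy)ethan-1-one
Conditions: MnO2 (activated, excess), CH2Cl2, rt
Reagents that add atoms: none
Why: Activated MnO2 oxidises the electron-rich benzylic carbinol to the aryl ketone under neutral heterogeneous conditions, which should leave the free phenol, the MOM ethers and the terminal alkene alone.

Step 10
Reactants: 17 1-[2-hydroxy-4,6-bis(methoxymethoxy)-3-(2-methylbut-3-en-2-yl)phenyl]-2-(methoxymethoxy)ethan-1-one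
Product: 19 3,5,7-tris(methoxymethoxy)-8-(2-methylbut-3-en-2-yl)-4H-chromen-4-one, via enaminone 18 (not isolated)
Conditions: Me2NCH(OMe)2, PhMe, 90 °C; then AcOH (2 equiv), 60 °C
Reagents that add atoms: N,N-dimethylformamide dimethyl acetal, COC(OC)N(C)C
Why: Condensation of the α-methylene ketone with the amide acetal gives the enaminone, and addition–elimination of the ortho phenol with loss of dimethylamine closes the pyranone ring, the standard enaminone route to chromones, here in its 3-alkoxy variant.

Step 11
Reactants: 20 4-bromo-2-methoxyphenol; 21 3-chloro-3-methylbut-1-yne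
Product: 22 4-bromo-2-methoxy-1-[(2-methylbut-3-yn-2-yl)oxy]benzene
Conditions: DBU, CuCl2 (cat.), MeCN, 0 °C
Reagents that add atoms: none
Why: Copper-catalysed O-alkylation of a phenol with a tertiary propargylic chloride gives the 1,1-dimethylpropargyl aryl ether under mild base without elimination of the chloride.

Step 12
Reactants: 22 4-bromo-2-methoxy-1-[(2-methylbut-3-yn-2-yl)oxy]benzene
Product: 23 6-bromo-8-methoxy-2,2-dimethyl-2H-chromene
Conditions: PhNEt2, 180 °C
Reagents that add atoms: none
Why: Thermal aryl propargyl ether Claisen rearrangement to the only free ortho position, followed by 1,5-hydrogen shift and oxa-6π electrocyclisation, gives the 2,2-dimethylchromene, the methoxy group blocking the other ortho site.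

Step 13
Reactants: 23 6-bromo-8-methoxy-2,2-dimethyl-2H-chromene
Product: 24 6-bromo-2,2-dimethyl-2H-chromen-8-ol
Conditions: NaSEt, DMF, 120 °C; dilute aq HCl work-up
Reagents that add atoms: none
Why: SN2 demethylation of the aryl methyl ether by thiolate attacks only the methyl carbon, so the tertiary chromene ether, the aryl bromide and the styrenic alkene should be untouched.

Step 14
Reactants: 24 6-bromo-2,2-dimethyl-2H-chromen-8-ol
Product: 25 6-bromo-8-(methoxymethoxy)-2,2-dimethyl-2H-chromene
Conditions: MOMCl, i-Pr2NEt, CH2Cl2, 0 °C to rt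
Reagents that add atoms: chloromethyl methyl ether, COCCl
Why: Standard MOM protection of a phenol by O-alkylation, chosen so that all four protecting groups of the coupled product are of one kind.

Step 15
Reactants: 19 3,5,7-tris(methoxymethoxy)-8-(2-methylbut-3-en-2-yl)-4H-chromen-4-one; 25 6-bromo-8-(methoxymethoxy)-2,2-dimethyl-2H-chromene
Product: 27 3,5,7-tris(methoxymethoxy)-2-[8-(methoxymethoxy)-2,2-dimethyl-2H-chromen-6-yl]-8-(2-methylbut-3-en-2-yl)-4H-chromen-4-one, via chromonylzinc chloride 26 (not isolated)
Conditions: TMPZnCl·LiCl (TMP = 2,2,6,6-tetramethylpiperidide), THF, 25 °C; then 25, Pd(OAc)2, SPhos, 50 °C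
Reagents that add atoms: none
Why: The C2–H of the chromone, acidified by the ring oxygen and the adjacent C3 MOM-oxy group (C3 itself is blocked), is zincated by the hindered amide base, and Negishi cross-coupling of this heteroarylzinc with the electron-rich aryl bromide forms the C2–C1′ bond under conditions that tolerate MOM ethers and alkenes.

Step 16
Reactants: 27 3,5,7-tris(methoxymethoxy)-2-[8-(methoxymethoxy)-2,2-dimethyl-2H-chromen-6-yl]-8-(2-methylbut-3-en-2-yl)-4H-chromen-4-one
Product: 28 Broussonol A, 3,5,7-trihydroxy-2-(8-hydroxy-2,2-dimethyl-2H-chromen-6-yl)-8-(2-methylbut-3-en-2-yl)-4H-chromen-4-one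
Conditions: HCl (3 M aq), MeOH/THF, 45 °C
Reagents that add atoms: none
Why: Acid-catalysed acetal methanolysis removes all four MOM ethers, and dilute acid at moderate temperature should leave the chromene and the terminal vinyl group (which could protonate only to a secondary cation) intact.

Compound list
1 | phloroglucinol (benzene-1,3,5-triol) | Oc1cc(O)cc(O)c1 | starting material
2 | 3,5-bis(methoxymethoxy)phenol | COCOc1cc(O)cc(OCOC)c1 | intermediate
3 | 3,5-bis(methoxymethoxy)phenyl N-(propan-2-yl)carbamate | COCOc1cc(OCOC)cc(OC(=O)NC(C)C)c1 | intermediate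
4 | 3,5-bis(methoxymethoxy)phenyl N-(propan-2-yl)-N-(trimethylsilyl)carbamate (not isolated) | COCOc1cc(OCOC)cc(OC(=O)N(C(C)C)[Si](C)(C)C)c1 | intermediate
5 | 2-lithio-3,5-bis(methoxymethoxy)phenyl N-(propan-2-yl)-N-(trimethylsilyl)carbamate (not isolated) | COCOc1cc(OCOC)c([Li])c(OC(=O)N(C(C)C)[Si](C)(C)C)c1 | intermediate
6 | 3,5-bis(methoxymethoxy)-2-(trimethylsilyl)phenyl N-(propan-2-yl)-N-(trimethylsilyl)carbamate (not isolated) | COCOc1cc(OCOC)c([Si](C)(C)C)c(OC(=O)N(C(C)C)[Si](C)(C)C)c1 | intermediate
7 | 3,5-bis(methoxymethoxy)-2-(trimethylsilyl)phenyl N-(propan-2-yl)carbamate | COCOc1cc(OCOC)c([Si](C)(C)C)c(OC(=O)NC(C)C)c1 | intermediate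
8 | 3,5-bis(methoxymethoxy)-2-(trimethylsilyl)phenol (not isolated) | COCOc1cc(OCOC)c([Si](C)(C)C)c(O)c1 | intermediate
9 | 3,5-bis(methoxymethoxy)-2-(trimethylsilyl)phenyl trifluoromethanesulfonate | COCOc1cc(OCOC)c([Si](C)(C)C)c(OS(=O)(=O)C(F)(F)F)c1 | intermediate
10 | 3-methylbut-2-en-1-ol | CC(C)=CCO | starting material
11 | potassium 3-methylbut-2-en-1-olate | CC(C)=CC[O-].[K+] | intermediate
12 | 3,5-bis(methoxymethoxy)benzyne (not isolated) | COCOC1=CC#CC(OCOC)=C1 | intermediate
13 | [2,4-bis(methoxymethoxy)-6-[(3-methylbut-2-en-1-yl)oxy]phenyl]potassium (not isolated) | CC(C)=CCOc1cc(OCOC)cc(OCOC)c1[K] | intermediate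
14 | 3,5-bis(methoxymethoxy)-2-(2-methylbut-3-en-2-yl)phenol | C=CC(C)(C)c1c(O)cc(OCOC)cc1OCOC | intermediate
15 | 2-hydroxy-4,6-bis(methoxymethoxy)-3-(2-methylbut-3-en-2-yl)benzaldehyde | C=CC(C)(C)c1c(O)c(C=O)c(OCOC)cc1OCOC | intermediate
16 | 2-[1-hydroxy-2-(methoxymethoxy)ethyl]-3,5-bis(methoxymethoxy)-6-(2-methylbut-3-en-2-yl)phenol, racemic | C=CC(C)(C)c1c(O)c(C(O)COCOC)c(OCOC)cc1OCOC | intermediate
17 | 1-[2-hydroxy-4,6-bis(methoxymethoxy)-3-(2-methylbut-3-en-2-yl)phenyl]-2-(methoxymethoxy)ethan-1-one | C=CC(C)(C)c1c(O)c(C(=O)COCOC)c(OCOC)cc1OCOC | intermediate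
18 | 3-(dimethylamino)-1-[2-hydroxy-4,6-bis(methoxymethoxy)-3-(2-methylbut-3-en-2-yl)phenyl]-2-(methoxymethoxy)prop-2-en-1-one, alkene geometry not defined (not isolated) | C=CC(C)(C)c1c(O)c(C(=O)C(OCOC)=CN(C)C)c(OCOC)cc1OCOC | intermediate
19 | 3,5,7-tris(methoxymethoxy)-8-(2-methylbut-3-en-2-yl)-4H-chromen-4-one | C=CC(C)(C)c1c(OCOC)cc(OCOC)c2c(=O)c(OCOC)coc12 | intermediate
20 | 4-bromo-2-methoxyphenol | COc1cc(Br)ccc1O | starting material
21 | 3-chloro-3-methylbut-1-yne | C#CC(C)(C)Cl | starting material
22 | 4-bromo-2-methoxy-1-[(2-methylbut-3-yn-2-yl)oxy]benzene | COc1cc(Br)ccc1OC(C)(C)C#C | intermediate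
23 | 6-bromo-8-methoxy-2,2-dimethyl-2H-chromene | COc1cc(Br)cc2c1OC(C)(C)C=C2 | intermediate
24 | 6-bromo-2,2-dimethyl-2H-chromen-8-ol | Oc1cc(Br)cc2c1OC(C)(C)C=C2 | intermediate
25 | 6-bromo-8-(methoxymethoxy)-2,2-dimethyl-2H-chromene | COCOc1cc(Br)cc2c1OC(C)(C)C=C2 | intermediate
26 | chlorido[3,5,7-tris(methoxymethoxy)-8-(2-methylbut-3-en-2-yl)-4-oxo-4H-chromen-2-yl]zinc, LiCl complex (not isolated) | C=CC(C)(C)c1c(OCOC)cc(OCOC)c2c(=O)c(OCOC)c([Zn]Cl)oc12 | intermediate
27 | 3,5,7-tris(methoxymethoxy)-2-[8-(methoxymethoxy)-2,2-dimethyl-2H-chromen-6-yl]-8-(2-methylbut-3-en-2-yl)-4H-chromen-4-one | C=CC(C)(C)c1c(OCOC)cc(OCOC)c2c(=O)c(OCOC)c(-c3cc(OCOC)c4c(c3)C=CC(C)(C)O4)oc12 | intermediate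
28 | Broussonol A, 3,5,7-trihydroxy-2-(8-hydroxy-2,2-dimethyl-2H-chromen-6-yl)-8-(2-methylbut-3-en-2-yl)-4H-chromen-4-one (no stereocentre) | C=CC(C)(C)c1c(O)cc(O)c2c(=O)c(O)c(-c3cc(O)c4c(c3)C=CC(C)(C)O4)oc12 | target

Total step count: 16.
Longest linear sequence: 11 steps (steps 1, 2, 3, 4, 6, 7, 8, 9, 10, 15 and 16, from phloroglucinol). The chromene branch (steps 11 to 14) and the alkoxide (step 5) are convergent.

Steps most likely to fail

Step 6. The aryl carbanion may be protonated before it reaches the alkene, which would give the simple aryl prenyl ether. Further risks are attack of the alkoxide on the sulfonyl sulfur instead of aryne formation, internal proton transfer from the allylic positions, and arylation of the product phenoxide by a second aryne. The fallback sets out from 2 and uses known chemistry. O-Alkylation with 1-bromo-3-methylbut-2-ene (K2CO3, acetone, reflux) should give 1,3-bis(methoxymethoxy)-5-[(3-methylbut-2-en-1-yl)oxy]benzene F1. Thermal aromatic Claisen rearrangement of F1 (PhNEt2, about 190 °C) to either of the two equivalent ortho positions should give the inverted allyl group, and the route is rejoined at 14. Any F1 formed by premature protonation in step 6 can be fed into the same rearrangement.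

Step 15. Zincation at C2 may be incomplete, the zinc species may be protonated again, or transmetalation and reductive elimination may be slow at the position crowded by the C3 MOM-oxy group. The fallback builds ring C by condensation instead of cross-coupling and sets out from 17 and 25. Bromine–lithium exchange on 25 (n-BuLi, THF, −78 °C) and quenching with methyl chloroformate should give methyl 8-(methoxymethoxy)-2,2-dimethyl-2H-chromene-6-carboxylate F2. Crossed Claisen condensation of the dianion of 17 (LiN(SiMe3)2, 3.5 equiv, THF, −78 °C to rt) with F2 should give 1-[2-hydroxy-4,6-bis(methoxymethoxy)-3-(2-methylbut-3-en-2-yl)phenyl]-2-(methoxymethoxy)-3-[8-(methoxymethoxy)-2,2-dimethyl-2H-chromen-6-yl]propane-1,3-dione F3 (racemic, enolisable). Treatment of F3 with HCl in MeOH at 45 °C should bring about cyclodehydration to the flavone and loss of all MOM groups in one operation, so the route is rejoined at the target 28.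

Step 3. Lithiation may take place between the two MOM-oxy groups instead of beside the carbamate, or the carbamoyl group may migrate to carbon (anionic Fries shift) on warming. The fallback replaces directed metalation by halogen–metal exchange and sets out from 2. Amine-catalysed ortho-selective bromination (NBS, i-Pr2NH cat., CH2Cl2, 0 °C) should give 2-bromo-3,5-bis(methoxymethoxy)phenol F4. O-Silylation with hexamethyldisilazane (THF, reflux) should give [2-bromo-3,5-bis(methoxymethoxy)phenoxy]trimethylsilane F5. Bromine–lithium exchange on F5 (n-BuLi, THF, −78 °C) triggers the 1,3 oxygen-to-carbon silyl shift (retro-Brook) to the lithium phenoxide of 8, which is triflated in the flask with PhNTf2, and the route is rejoined at 9.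

Further compounds
F1 | step 6 | 1,3-bis(methoxymethoxy)-5-[(3-methylbut-2-en-1-yl)oxy]benzene | CC(C)=CCOc1cc(OCOC)cc(OCOC)c1
F2 | step 15 | methyl 8-(methoxymethoxy)-2,2-dimethyl-2H-chromene-6-carboxylate | COCOc1cc(C(=O)OC)cc2c1OC(C)(C)C=C2
F3 | step 15 | 1-[2-hydroxy-4,6-bis(methoxymethoxy)-3-(2-methylbut-3-en-2-yl)phenyl]-2-(methoxymethoxy)-3-[8-(methoxymethoxy)-2,2-dimethyl-2H-chromen-6-yl]propane-1,3-dione (racemic) | C=CC(C)(C)c1c(O)c(C(=O)C(OCOC)C(=O)c2cc(OCOC)c3c(c2)C=CC(C)(C)O3)c(OCOC)cc1OCOC
F4 | step 3 | 2-bromo-3,5-bis(methoxymethoxy)phenol | COCOc1cc(O)c(Br)c(OCOC)c1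
F5 | step 3 | [2-bromo-3,5-bis(methoxymethoxy)phenoxy]trimethylsilane | COCOc1cc(O[Si](C)(C)C)c(Br)c(OCOC)c1
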